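## Structural features

The target is an ansa-bridged aminophenol. Ring A is the arene C16–C21, carrying the free hydroxyl at C18, the anilide nitrogen at C20 and the ether oxygen at C21. Ring B is an eight-membered benzoxocane (C21–O–C11–C12–C13–C14–C15–C16) fused to ring A. Ring C is the 15-membered lactam that runs from N through C1–C11 and closes through the same ether oxygen, so C11 is the branch point of both rings.

The stereocentres fall into four groups: the contiguous triad C10 (S, methyl), C11 (R, aryl ether), C12 (S, methoxy) with 10,11-syn and 11,12-anti relationships; the remote C14 (R) in ring B; the vicinal syn pair C6 (S, methoxy) and C7 (S, carbamate) next to the Z-trisubstituted C8=C9 alkene; and the isolated quaternary carbinol C2 (S) alpha to the amide. The fragile groups are the C4 ketone (beta to the C6 methoxy group, so prone to elimination, and beta to the tertiary C2 hydroxyl, so prone to retro-aldol cleavage), the primary carbamate on the allylic C7, and the electron-rich 4-alkoxy-aminophenol ring.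

The real difficulty is the C1–C7 segment: a 1,3,5-oxygenated chain with a quaternary carbinol, an enolisable ketone and a hindered anilide junction, which has to be attached to a valuable benzoxocane without disturbing its stereocentres. The key step uses the fact that C4 sits between two methylene groups, C3 and C5, each leading to an oxygen-bearing stereocentre (C2 and C6). Both C–O bonds can be read as former epoxide oxygens, so C4 can enter as a doubly nucleophilic masked carbonyl carbon.

## Logic of the disconnections

**46 back to 41.** The last operations only unmask groups: the two Si–O bonds (C18 and C2), the two C–S bonds at C4, and the carbamoyl C–O bond at C7 are cut in that order. The ketone stays masked and the phenol and tertiary alcohol stay silylated until all base or heat steps are past. The demand is a selective cleavage of the secondary allylic silyl ether in 41 in the presence of a tertiary and an aryl silyl ether.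

**41 back to 35.** The amide N–C1 bond is cut, giving amino acid 40. The acid comes from 35 by methylation of the C6 hydroxyl, release and oxidation of C1, and removal of the nitrogen mask. This opens the 15-membered ring at its only heteroatom–carbonyl bond. The forward step has to acylate a hindered aniline with an alpha-quaternary acid, and the oxidation has to spare sulfur and the pyrrole.

**35 back to 31, 30 and 27.** C3–C4 and C4–C5 are cut together. C4 becomes the dithiane carbon of 31, and C3 and C5 become the methylene termini of epoxides 30 and 27. This splits the molecule into a one-carbon linchpin, a three-carbon piece carrying C2, and the whole benzoxocane half, and it delivers C2 and C6 as preformed stereocentres. The forward step must open each epoxide once, in order, at its CH2.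

**27 back to 18 and 19.** The epoxide C5–O/C6–O is traced to diol 24 with inversion at C6, and C7–C8 is cut to alkenyl iodide 18 and aldehyde 19. The inversion lets the Felkin-type (6,7-anti) addition to the inexpensive aldehyde 19 deliver the 6,7-syn epoxide. The demand is facial control at C7 and a clean primary/secondary differentiation in 24.

**18 back to 13.** C8=C9 is cut to aldehyde 17, and the aniline mask is traced to nitro compound 13. The iodo-olefination must give the Z geometry on a beta-aryloxy aldehyde without epimerising C10, and the nitrogen must be masked before any organolithium is used.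

**13 back to 9 and 4.** The C14–H bond, then C13=C14, then C15–C16, then C21–O are cut in turn (12, 11, 10). Ring B is reduced to an aryl fluoride and an acyclic alcohol whose vinyl group is already in place. The forward steps need a ring-closing metathesis to a trisubstituted cyclooctene and a face-selective hydrogenation that sets C14.

**9 back to 5, 4 back to 1, and 30 back to 28.** C11–C12 is cut to aldehyde 7, which comes from ester 5. The C18–O bond of 4 is cut to 1. The epoxide oxygen of 30 is cut to allylic alcohol 28. Each fragment then rests on one purchasable chiral or achiral building block. The demands are an anti-selective alkoxyallylation on the correct aldehyde face, a meta-selective C–H oxygenation, and an enantioselective epoxidation.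

## Other disconnections considered

**Alternative 1:** The cut is C13=C14 inside ring B. In the forward sense the second-generation Grubbs catalyst joins a C13 vinyl group and a C14 methallyl alkene to give the nitro benzoxocine A1, and a hydrogenation directed by the C12 methoxy group then sets C14.

- In favour: both alkenes arrive for free (the vinyl group is what the alkoxyallylation leaves behind, the methallyl group comes from one cross-coupling), the benzo fusion and the aryl ether pre-organise the eight-membered closure, and C14 needs no second chiral building block.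
- Against, as the centre of a plan: it forms one bond that is then saturated, joins no fragments, and leaves the whole C1–C8 chain to be grown linearly. The C14 configuration rests on the conformation of a flexible ring.
- Comparison: this cut and the chosen one address different parts of the molecule. The chosen route closes ring B in this same way (A1 is the same compound as 12), so on the ring the alternative is the equal of the chosen plan. On convergence and step economy for the ansa chain the linchpin plan is ahead, because one operation forms two skeletal bonds and unites three fragments.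

**Alternative 2:** The cut is the aryl C20–N bond. In the forward sense CuI (monovalent copper) with N,N'-dimethylethylenediamine and K3PO4 couples the C1 primary amide of the open-chain bromide A2 with its C20 aryl bromide (an intramolecular Goldberg amidation) and closes the 15-membered ring to A3.

- In favour: the ring closes at an unhindered primary amide nitrogen instead of by acylating a hindered aniline with a quaternary acid; the tertiary C2 hydroxyl can stay free; no aniline has to be masked and unmasked. On the ring-closing step itself, and on protecting-group economy at nitrogen, this alternative is the better of the two.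
- Against it here: the arene would need a bromide at C20, so the nitro group that activates the C21–O bond formation in the chosen route and later becomes the nitrogen is lost, and two aryl bromides (C16 and C20) would have to be told apart. Hot basic copper conditions and a sulfur ketal do not go well together, which is why A3 carries a dioxolane; that in turn removes the dithiane from the chain assembly.
- Comparison: the mechanism is metal-mediated C–N coupling against acyl substitution. The step count of the endgame should be similar or slightly lower, but the convergent C3–C5 union of the chosen plan would have to be replaced by a longer chain synthesis.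

**Alternative 3:** The cut is C1–C2. In the forward sense the C20 isocyanide of A4 adds to its C2 methyl ketone under pyridinium trifluoroacetate (a Passerini-type addition in which trifluoroacetate traps the nitrilium ion), and acyl transfer and hydrolysis then leave the tertiary alpha-hydroxy amide and the closed macrolactam A5.

- In favour: the amide, the quaternary carbinol and the ring are made in one step; there is no C1 alcohol to oxidise next to sulfur and no hindered acid to activate. On step economy of the endgame, and probably on reliability of the ring closure, it is the equal or the better of the chosen plan. It also keeps the C4 dithiane, so it is compatible with a dithiane-based chain assembly.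
- Against it here: C2 is created during the macrocyclisation with nothing but the ring conformation to control it, whereas the chosen plan brings C2 in from an enantioselective epoxidation. The isocyanide must be prepared from the free aniline late in the sequence, in the presence of the carbamate.
- Comparison: on stereochemical certainty at C2 the chosen plan is ahead; on the number and mildness of the closing steps the alternative is ahead.

Key step: step 21

**Remarks on the chemistry.**
- Numbering: C1 (amide carbonyl) to C15 (benzylic carbon), arene C16–C21. The target is 2S,6S,7S,8Z,10S,11R,12S,14R.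
- The structures of the three coupling partners and of the coupling product are stereochemically consistent with the target and are used unchanged as 31, 30, 27 and 35.
- The 3-hydroxy-2-methylpropanoate is taken as its S enantiomer. Its CH2OH carbon then becomes C9 and its ester carbon C11 directly; the R enantiomer would need an exchange of termini to give the same C10 centre.
- The 11,12-anti relationship requires an E-configured gamma-methoxyallyl reagent.
- The 6,7-syn epoxide is reached from the 6,7-anti adduct of (R)-glyceraldehyde acetonide by closing the epoxide with inversion at C6.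
- Assumption: (R)-2,2-dimethyl-1,3-dioxolane-4-carbaldehyde, methoxyallene, (−)-Ipc2BH (from (+)-alpha-pinene), tributyl(2-methylallyl)stannane and 2-(tert-butyldimethylsilyl)-1,3-dithiane are purchased.

## Route

Step 1
Reactants: 1 1-bromo-2-fluoro-3-nitrobenzene
Product: 3 3-bromo-4-fluoro-5-nitrophenol, via aryl pinacol boronate 2 (not isolated)
Conditions: [Ir(OMe)(cod)]2 (cat.), 4,4'-di-tert-butyl-2,2'-bipyridine, B2pin2, THF, 80 °C; then KHSO5 (as 2KHSO5·KHSO4·K2SO4), acetone/H2O, rt
Reagents that add atoms: potassium peroxymonosulfate, [K+].[O-]S(=O)(=O)OO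
Why: Iridium-catalysed aromatic C–H borylation is sterically controlled and should select the C–H para to fluorine, the only one without an ortho substituent; peroxymonosulfate then oxidises the C–B bond to the phenol (one-pot borylation–oxidation).

Step 2
Reactants: 3 3-bromo-4-fluoro-5-nitrophenol
Product: 4 (3-bromo-4-fluoro-5-nitrophenoxy)triisopropylsilane
Conditions: TIPSCl, imidazole, DMF, rt
Reagents that add atoms: chlorotriisopropylsilane, CC(C)[Si](Cl)(C(C)C)C(C)C
Why: Standard silylation of a phenol; the bulky silyl ether keeps the oxygen from becoming a phenoxide, which would shut down the later nucleophilic aromatic substitution.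

Step 3
Reactants: 5 methyl (S)-3-hydroxy-2-methylpropanoate
Product: 6 methyl (S)-3-(tert-butyldimethylsilyloxy)-2-methylpropanoate
Conditions: TBSCl, imidazole, CH2Cl2, rt
Reagents that add atoms: tert-butylchlorodimethylsilane, CC(C)(C)[Si](C)(C)Cl
Why: Silylation of the primary alcohol; a non-chelating silyl ether is wanted at C9 so that the next carbonyl addition follows the Felkin–Anh sense.

Step 4
Reactants: 6 methyl (S)-3-(tert-butyldimethylsilyloxy)-2-methylpropanoate
Product: 7 (S)-3-(tert-butyldimethylsilyloxy)-2-methylpropanal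
Conditions: i-Bu2AlH, CH2Cl2, −78 °C; aqueous potassium sodium tartrate (KNaC4H4O6)
Reagents that add atoms: none
Why: Partial reduction of the ester stops at the aluminium hemiacetal at low temperature; the aldehyde is used at once so that the C10 centre does not epimerise.

Step 5
Reactants: 7 (S)-3-(tert-butyldimethylsilyloxy)-2-methylpropanal
Product: 9 (2S,3R,4S)-1-(tert-butyldimethylsilyloxy)-4-methoxy-2-methylhex-5-en-3-ol, via O-diisopinocampheylboryl ether 8 (not isolated)
Conditions: (−)-Ipc2BH, methoxyallene, THF, −40 to 0 °C; 7, −78 to −20 °C; then NaOH, H2O2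
Reagents that add atoms: methoxyallene, COC=C=C
Why: Hydroboration of the terminal allene double bond gives the E-configured gamma-methoxyallylborane after 1,3-boron shift, which adds through a chair transition state to set C11 and C12 anti (asymmetric alkoxyallylboration); the (−)-diisopinocampheyl reagent attacks the aldehyde Si face, which is also the Felkin–Anh face of 7, so reagent and substrate control are matched for 10,11-syn.

Step 6
Reactants: 9 (2S,3R,4S)-1-(tert-butyldimethylsilyloxy)-4-methoxy-2-methylhex-5-en-3-ol; 4 (3-bromo-4-fluoro-5-nitrophenoxy)triisopropylsilane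
Product: 10 bromo nitro aryl ether (10S,11R,12S) with C21–O–C11 bond; 16-Br; 20-NO2; 18-OTIPS; 9-OTBS; C13 vinyl
Conditions: KN(SiMe3)2, THF, −78 to 0 °C
Reagents that add atoms: none
Why: Nucleophilic aromatic substitution of the fluoride activated by the ortho nitro group; the C11–O bond of the alkoxide is not broken, so C11 keeps its configuration.

Step 7
Reactants: 10 bromo nitro aryl ether (10S,11R,12S)
Product: 11 methallyl nitro aryl ether (10S,11R,12S) with 2-methylallyl at C16 and vinyl at C13
Conditions: Pd(PPh3)4, tributyl(2-methylallyl)stannane, toluene, 100 °C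
Reagents that add atoms: tributyl(2-methylallyl)stannane, CCCC[Sn](CCCC)(CCCC)CC(C)=C
Why: Stille coupling of an electron-poor aryl bromide under neutral conditions, which avoids base-induced migration of the new double bond into conjugation with the nitroarene.

Step 8
Reactants: 11 methallyl nitro aryl ether (10S,11R,12S)
Product: 12 nitro benzoxocine (10S,11R,12S,13Z) with ring B closed through C13=C14; 9-OTBS; 18-OTIPS; 20-NO2
Conditions: second-generation Grubbs catalyst RuCl2(=CHPh)(H2IMes)(PCy3) (cat.), toluene, 80 °C, high dilution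
Reagents that add atoms: none
Why: Ring-closing metathesis between the monosubstituted and the 1,1-disubstituted alkene, with loss of ethylene; the arene and the aryl ether hold the two chains close, which favours the eight-membered ring over oligomers.

Step 9
Reactants: 12 nitro benzoxocine (10S,11R,12S,13Z)
Product: 13 nitro benzoxocane (10S,11R,12S,14R); 9-OTBS; 18-OTIPS; 20-NO2
Conditions: [Ir(cod)(PCy3)(py)]PF6 (cat.), H2 (1 atm), CH2Cl2, rt
Reagents that add atoms: none
Why: Directed homogeneous hydrogenation: the cationic iridium binds the C12 methoxy oxygen and delivers hydrogen to the alkene face cis to it, which is also the face away from the C11 side chain, so the C14 methyl ends trans to the methoxy group (14R); the nitro group is not reduced by this catalyst.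

Step 10
Reactants: 13 nitro benzoxocane (10S,11R,12S,14R)
Product: 14 amino benzoxocane (10S,11R,12S,14R); 9-OTBS; 18-OTIPS; 20-NH2
Conditions: Zn, AcOH, EtOH, 0 °C to rt
Reagents that add atoms: none
Why: Dissolving-metal reduction of an aromatic nitro group to the aniline; silyl ethers and the aryl ether are inert.

Step 11
Reactants: 14 amino benzoxocane (10S,11R,12S,14R)
Product: 16 pyrrole alcohol (10S,11R,12S,14R); 20-(2,5-dimethylpyrrol-1-yl); 18-OTIPS; 9-OH, via pyrrole silyl ether 15 (not isolated)
Conditions: hexane-2,5-dione, p-TsOH·H2O (cat.), toluene, 80 °C; then MeOH, rt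
Reagents that add atoms: hexane-2,5-dione, CC(=O)CCC(C)=O
Why: Paal–Knorr condensation masks the aniline as a 2,5-dimethylpyrrole that has no N–H and resists organolithiums; the same acid in methanol then removes the primary silyl ether while the aryl silyl ether stays.

Step 12
Reactants: 16 pyrrole alcohol (10S,11R,12S,14R)
Product: 17 C9 aldehyde (10R by rule change only; 11R,12S,14R); 20-(2,5-dimethylpyrrol-1-yl); 18-OTIPS
Conditions: Dess–Martin periodinane, NaHCO3, CH2Cl2, 0 °C
Reagents that add atoms: none
Why: Buffered Dess–Martin oxidation gives the alpha-methyl, beta-aryloxy aldehyde without base, so neither epimerisation at C10 nor elimination of the aryloxide is expected; the aldehyde is used directly.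

Step 13
Reactants: 17 C9 aldehyde (11R,12S,14R)
Product: 18 Z-alkenyl iodide (8Z,10S,11R,12S,14R) with C9=C8(CH3)I; 20-(2,5-dimethylpyrrol-1-yl); 18-OTIPS
Conditions: [Ph3PEt]I, n-BuLi, THF, 0 °C; I2, −78 °C; NaN(SiMe3)2, −20 °C; 17, −78 °C
Reagents that add atoms: ethyltriphenylphosphonium iodide, CC[P+](c1ccccc1)(c1ccccc1)c1ccccc1.[I-]; iodine, II
Why: Stork–Zhao olefination with the alpha-iodoethylidene ylide; the unstabilised ylide reacts under kinetic control and should place iodine cis to the C10 chain (Z), and the low temperature limits enolisation of the aldehyde.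

Step 14
Reactants: 18 Z-alkenyl iodide (8Z,10S,11R,12S,14R); 19 (R)-2,2-dimethyl-1,3-dioxolane-4-carbaldehyde
Product: 22 C7 allylic alcohol acetonide (6R,7S,8Z,10S,11R,12S,14R), via alkenyllithium 20 (not isolated), via alkenyltitanium triisopropoxide 21 (not isolated)
Conditions: t-BuLi, Et2O, −78 °C; ClTi(OiPr)3, −78 °C; 19, −78 to −30 °C
Reagents that add atoms: none
Why: Iodine–lithium exchange and transmetalation keep the alkene geometry; the weakly Lewis acidic alkenyltitanium reagent cannot chelate the alpha-oxygen, so addition should follow the polar Felkin–Anh model and give the 6,7-anti carbinol (7S).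

Step 15
Reactants: 22 C7 allylic alcohol acetonide (6R,7S,8Z,10S,11R,12S,14R)
Product: 23 C7 silyl ether acetonide (6R,7S,8Z,10S,11R,12S,14R); 7-OTBS
Conditions: TBSOTf, 2,6-lutidine, CH2Cl2, −78 to 0 °C
Reagents that add atoms: tert-butyldimethylsilyl trifluoromethanesulfonate, CC(C)(C)[Si](C)(C)OS(=O)(=O)C(F)(F)F
Why: Silyl triflate silylation of a hindered secondary allylic alcohol; the group must survive the dithiane anion and be removable later in the presence of a tertiary and an aryl silyl ether.

Step 16
Reactants: 23 C7 silyl ether acetonide (6R,7S,8Z,10S,11R,12S,14R)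
Product: 24 C5,C6 diol (6R,7S,8Z,10S,11R,12S,14R); 7-OTBS
Conditions: camphorsulfonic acid (cat.), MeOH, 0 °C
Reagents that add atoms: none
Why: Acid-catalysed transketalisation of a terminal acetonide is much faster than cleavage of a hindered secondary or an aryl silyl ether, so only the diol is released.

Step 17
Reactants: 24 C5,C6 diol (6R,7S,8Z,10S,11R,12S,14R)
Product: 26 C5 acetate C6 mesylate (6R,7S,8Z,10S,11R,12S,14R), via primary acetate 25 (not isolated)
Conditions: AcCl, 2,4,6-collidine, CH2Cl2, −78 °C; then MsCl, Et3N, −78 to 0 °C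
Reagents that add atoms: acetyl chloride, CC(=O)Cl; methanesulfonyl chloride, CS(=O)(=O)Cl
Why: Acetyl chloride with a hindered pyridine base acylates the primary hydroxyl selectively at low temperature; the remaining secondary hydroxyl is then sulfonylated through the sulfene, which tolerates the crowded C6 position.

Step 18
Reactants: 26 C5 acetate C6 mesylate (6R,7S,8Z,10S,11R,12S,14R)
Product: 27 benzoxocane C5–C6 epoxide (6S,7S,8Z,10S,11R,12S,14R); 7-OTBS; 18-OTIPS; 20-(2,5-dimethylpyrrol-1-yl)
Conditions: K2CO3, MeOH, 0 °C
Reagents that add atoms: none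
Why: Methanolysis of the acetate frees the C5 alkoxide, which displaces the C6 mesylate from the rear (3-exo-tet epoxide closure); the inversion turns 6R into 6S and the 6,7-anti diol into the 6,7-syn epoxide, and the short cold treatment spares the aryl silyl ether.

Step 19
Reactants: 28 2-methylprop-2-en-1-ol
Product: 29 (R)-(2-methyloxiran-2-yl)methanol
Conditions: Ti(OiPr)4 (cat.), D-(−)-diisopropyl tartrate (cat.), cumene hydroperoxide, 4 Å molecular sieves, CH2Cl2, −20 °C
Reagents that add atoms: cumene hydroperoxide, CC(C)(OO)c1ccccc1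
Why: Sharpless asymmetric epoxidation; the D-(−)-tartrate catalyst delivers oxygen to the face that gives the R epoxy alcohol, the opposite of the 2S sense seen with the L-(+)-ester.

Step 20
Reactants: 29 (R)-(2-methyloxiran-2-yl)methanol
Product: 30 (S)-triethyl[(2-methyloxiran-2-yl)methoxy]silane
Conditions: TESCl, imidazole, CH2Cl2, 0 °C
Reagents that add atoms: chlorotriethylsilane, CC[Si](Cl)(CC)CC
Why: Silylation of the primary alcohol (the descriptor changes from R to S by priority only); a primary triethylsilyl ether can later be removed beside tert-butyldimethylsilyl and triisopropylsilyl ethers.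

Step 21
Reactants: 31 2-(tert-butyldimethylsilyl)-1,3-dithiane; 30 (S)-triethyl[(2-methyloxiran-2-yl)methoxy]silane; 27 benzoxocane C5–C6 epoxide (6S,7S,8Z,10S,11R,12S,14R)
Product: 35 C1–C21 seco chain with C4 dithiane (2S,6S,7S,8Z,10S,11R,12S,14R); 1-OTES; 2-OTBS; 6-OH; 7-OTBS; 18-OTIPS; 20-(2,5-dimethylpyrrol-1-yl), via lithiated silyl dithiane 32 (not isolated), via tertiary lithium alkoxide 33 (not isolated), via rearranged lithiated dithiane 34 (not isolated)
Conditions: t-BuLi, Et2O, −78 to −45 °C; 30, −78 to −25 °C; 27, HMPA, THF, −78 °C to rt; NH4Cl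
Reagents that add atoms: none
Why: The lithiated silyl dithiane 32 opens the 2,2-disubstituted epoxide 30 at its CH2 (C3) in ether, where the tertiary lithium alkoxide 33 is stable and silicon stays on carbon. Adding HMPA together with the second epoxide triggers the 1,4-Brook rearrangement, which moves silicon from C4 to the C2 oxygen, caps the tertiary carbinol and regenerates a carbanion at C4 (34). That anion opens the monosubstituted epoxide 27 at C5 by SN2 attack, and protonation gives 35. The closest known reaction type is the three-component linchpin union of two different epoxides by a 2-silyl-1,3-dithiane under solvent-controlled Brook rearrangement. No ring is closed and no stereocentre is created; C2 and C6 come unchanged from the epoxides because only the methylene termini are attacked. The selectivity needed is one opening per epoxide, in the right order and at the unsubstituted carbon: the order is fixed by the solvent gate (no second carbanion exists before HMPA is added) and the regiochemistry by the preference of the bulky anion for the CH2 terminus. The valuable epoxide 27 is added last as the limiting component, and C4 stays a thioketal so that the beta-alkoxy ketone is not enolisable in the later base steps.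

Step 22
Reactants: 35 C1–C21 seco chain with C4 dithiane; 6-OH
Product: 36 C6 methyl ether of the seco chain (2S,6S,7S,8Z,10S,11R,12S,14R)
Conditions: KN(SiMe3)2, THF, −78 °C; MeOTf, −78 °C; Et3N quench
Reagents that add atoms: methyl trifluoromethanesulfonate, COS(=O)(=O)C(F)(F)F
Why: Williamson-type O-methylation of the potassium alkoxide with the most reactive methyl donor at −78 °C, so that trapping outruns 1,2-silyl migration from the C7 oxygen; the hindered thioketal sulfur is a much poorer nucleophile than the alkoxide, and excess triflate is destroyed cold.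

Step 23
Reactants: 36 C6 methyl ether of the seco chain
Product: 37 C1 primary alcohol (2S,6S,7S,8Z,10S,11R,12S,14R)
Conditions: PPTS, MeOH/CH2Cl2, 0 °C
Reagents that add atoms: none
Why: Mild acidic methanolysis removes the primary triethylsilyl ether far faster than the secondary and tertiary tert-butyldimethylsilyl ethers or the aryl triisopropylsilyl ether.

Step 24
Reactants: 37 C1 primary alcohol
Product: 38 C1 aldehyde (2S,6S,7S,8Z,10S,11R,12S,14R)
Conditions: SO3·pyridine, DMSO, i-Pr2NEt, CH2Cl2, 0 °C
Reagents that add atoms: none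
Why: Parikh–Doering oxidation is compatible with dithianes and electron-rich heteroarenes; the aldehyde has no alpha hydrogen and cannot epimerise.

Step 25
Reactants: 38 C1 aldehyde
Product: 39 C1 carboxylic acid (2S,6S,7S,8Z,10S,11R,12S,14R)
Conditions: NaClO2, NaH2PO4, 2-methyl-2-butene (large excess), t-BuOH/H2O, 0 °C
Reagents that add atoms: sodium chlorite, [Na+].[O-]Cl=O
Why: Pinnick oxidation of the aldehyde; the large excess of alkene scavenges hypochlorous acid before it can oxidise the thioketal sulfur or chlorinate the pyrrole.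

Step 26
Reactants: 39 C1 carboxylic acid
Product: 40 seco amino acid (2S,6S,7S,8Z,10S,11R,12S,14R); 20-NH2
Conditions: NH2OH·HCl, Et3N, i-PrOH/H2O, 80 °C
Reagents that add atoms: none
Why: Hydroxylamine opens the 2,5-dimethylpyrrole by transoximation (the reverse of the Paal–Knorr reaction) and frees the aniline; the dithiane keeps C4 from forming an oxime.

Step 27
Reactants: 40 seco amino acid
Product: 41 macrolactam with C4 dithiane (2S,6S,7S,8Z,10S,11R,12S,14R); 2-OTBS; 7-OTBS; 18-OTIPS
Conditions: BOP-Cl, i-Pr2NEt, toluene, 80 °C, slow addition at high dilution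
Reagents that add atoms: none
Why: Macrolactamisation through the mixed phosphinic anhydride, an activation suited to hindered acids and weakly nucleophilic anilines; the benzoxocane and the Z-alkene turn the chain ends toward each other, and dilution suppresses dimers.

Step 28
Reactants: 41 macrolactam with C4 dithiane
Product: 42 C7 alcohol macrolactam (2S,6S,7S,8Z,10S,11R,12S,14R); 2-OTBS; 18-OTIPS
Conditions: HF·pyridine, pyridine, THF, 0 °C
Reagents that add atoms: none
Why: Under buffered acidic fluoride the secondary allylic silyl ether should be cleaved before the tertiary silyl ether next to the amide carbonyl and before the aryl triisopropylsilyl ether, which is the slow one under acidic conditions.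

Step 29
Reactants: 42 C7 alcohol macrolactam
Product: 44 C7 carbamate macrolactam (2S,6S,7S,8Z,10S,11R,12S,14R), via N-trichloroacetyl carbamate 43 (not isolated)
Conditions: Cl3CC(O)NCO, CH2Cl2, 0 °C; then neutral Al2O3, rt
Reagents that add atoms: trichloroacetyl isocyanate, O=C=NC(=O)C(Cl)(Cl)Cl
Why: The acyl isocyanate carbamoylates the only free hydroxyl quickly, and the trichloroacetyl group is then removed on neutral alumina, conditions that leave the aryl silyl ether in place.

Step 30
Reactants: 44 C7 carbamate macrolactam
Product: 45 C4 ketone macrolactam (2S,6S,7S,8Z,10S,11R,12S,14R); 2-OTBS; 18-OTIPS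
Conditions: MeI, CaCO3, MeCN/H2O, 45 °C
Reagents that add atoms: water, O
Why: Alkylative hydrolysis of the dithiane (S-methylation, then attack of water) is non-oxidising and near neutral, so the electron-rich arene, the alkene and the new beta-alkoxy ketone should be untouched.

Step 31
Reactants: 45 C4 ketone macrolactam
Product: 46 CNP0122739.1 (2S,6S,7S,8Z,10S,11R,12S,14R)
Conditions: HF·pyridine, THF, rt
Reagents that add atoms: none
Why: Acidic fluoride removes the aryl and the tertiary silyl ether without the basic conditions that would cause retro-aldol cleavage at C2–C3 or elimination of the C6 methoxy group.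

## Compound list

1 | 1-bromo-2-fluoro-3-nitrobenzene | O=[N+]([O-])c1cccc(Br)c1F | starting material
2 | 2-(3-bromo-4-fluoro-5-nitrophenyl)-4,4,5,5-tetramethyl-1,3,2-dioxaborolane | CC1(C)OB(OC1(C)C)c1cc(Br)c(F)c([N+](=O)[O-])c1 | intermediate
3 | 3-bromo-4-fluoro-5-nitrophenol | Oc1cc(Br)c(F)c([N+](=O)[O-])c1 | intermediate
4 | (3-bromo-4-fluoro-5-nitrophenoxy)triisopropylsilane | CC(C)[Si](Oc1cc(Br)c(F)c([N+](=O)[O-])c1)(C(C)C)C(C)C | intermediate
5 | methyl (S)-3-hydroxy-2-methylpropanoate | C[C@@H](CO)C(=O)OC | starting material
6 | methyl (S)-3-(tert-butyldimethylsilyloxy)-2-methylpropanoate | C[C@@H](CO[Si](C)(C)C(C)(C)C)C(=O)OC | intermediate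
7 | (S)-3-(tert-butyldimethylsilyloxy)-2-methylpropanal | C[C@@H](CO[Si](C)(C)C(C)(C)C)C=O | intermediate
8 | O-diisopinocampheylboryl ether of 9 | C=C[C@H](OC)[C@H](OB([C@@H]1C[C@@H]2C[C@H]([C@H]1C)C2(C)C)[C@@H]1C[C@@H]2C[C@H]([C@H]1C)C2(C)C)[C@@H](C)CO[Si](C)(C)C(C)(C)C | intermediate
9 | (2S,3R,4S)-1-(tert-butyldimethylsilyloxy)-4-methoxy-2-methylhex-5-en-3-ol | C=C[C@H](OC)[C@H](O)[C@@H](C)CO[Si](C)(C)C(C)(C)C | intermediate
10 | bromo nitro aryl ether (10S,11R,12S): C11–O–C21 ether of 9 with the arene of 4 | C=C[C@H](OC)[C@H](Oc1c(Br)cc(O[Si](C(C)C)(C(C)C)C(C)C)cc1[N+](=O)[O-])[C@@H](C)CO[Si](C)(C)C(C)(C)C | intermediate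
11 | methallyl nitro aryl ether (10S,11R,12S): 2-methylallyl at C16 | C=C[C@H](OC)[C@H](Oc1c(CC(C)=C)cc(O[Si](C(C)C)(C(C)C)C(C)C)cc1[N+](=O)[O-])[C@@H](C)CO[Si](C)(C)C(C)(C)C | intermediate
12 | nitro benzoxocine (10S,11R,12S,13Z): ring B with C13=C14, 9-OTBS, 18-OTIPS, 20-NO2 | CO[C@H]1/C=C(/C)Cc2cc(O[Si](C(C)C)(C(C)C)C(C)C)cc([N+](=O)[O-])c2O[C@@H]1[C@@H](C)CO[Si](C)(C)C(C)(C)C | intermediate
13 | nitro benzoxocane (10S,11R,12S,14R) | CO[C@H]1C[C@H](C)Cc2cc(O[Si](C(C)C)(C(C)C)C(C)C)cc([N+](=O)[O-])c2O[C@@H]1[C@@H](C)CO[Si](C)(C)C(C)(C)C | intermediate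
14 | amino benzoxocane (10S,11R,12S,14R) | CO[C@H]1C[C@H](C)Cc2cc(O[Si](C(C)C)(C(C)C)C(C)C)cc(N)c2O[C@@H]1[C@@H](C)CO[Si](C)(C)C(C)(C)C | intermediate
15 | pyrrole silyl ether (10S,11R,12S,14R): 20-(2,5-dimethylpyrrol-1-yl), 9-OTBS | CO[C@H]1C[C@H](C)Cc2cc(O[Si](C(C)C)(C(C)C)C(C)C)cc(-n3c(C)ccc3C)c2O[C@@H]1[C@@H](C)CO[Si](C)(C)C(C)(C)C | intermediate
16 | pyrrole alcohol (10S,11R,12S,14R): 9-OH | CO[C@H]1C[C@H](C)Cc2cc(O[Si](C(C)C)(C(C)C)C(C)C)cc(-n3c(C)ccc3C)c2O[C@@H]1[C@@H](C)CO | intermediate
17 | C9 aldehyde (10R,11R,12S,14R) | CO[C@H]1C[C@H](C)Cc2cc(O[Si](C(C)C)(C(C)C)C(C)C)cc(-n3c(C)ccc3C)c2O[C@@H]1[C@@H](C)C=O | intermediate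
18 | Z-alkenyl iodide (8Z,10S,11R,12S,14R) | CO[C@H]1C[C@H](C)Cc2cc(O[Si](C(C)C)(C(C)C)C(C)C)cc(-n3c(C)ccc3C)c2O[C@@H]1[C@@H](C)/C=C(/C)I | intermediate
19 | (R)-2,2-dimethyl-1,3-dioxolane-4-carbaldehyde | O=C[C@H]1COC(C)(C)O1 | starting material
20 | alkenyllithium from 18 (geometry retained) | CO[C@H]1C[C@H](C)Cc2cc(O[Si](C(C)C)(C(C)C)C(C)C)cc(-n3c(C)ccc3C)c2O[C@@H]1[C@@H](C)/C=C(/C)[Li] | intermediate
21 | alkenyltitanium triisopropoxide from 20 (geometry retained) | CO[C@H]1C[C@H](C)Cc2cc(O[Si](C(C)C)(C(C)C)C(C)C)cc(-n3c(C)ccc3C)c2O[C@@H]1[C@@H](C)/C=C(/C)[Ti](OC(C)C)(OC(C)C)OC(C)C | intermediate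
22 | C7 allylic alcohol acetonide (6R,7S,8Z,10S,11R,12S,14R) | CO[C@H]1C[C@H](C)Cc2cc(O[Si](C(C)C)(C(C)C)C(C)C)cc(-n3c(C)ccc3C)c2O[C@@H]1[C@@H](C)/C=C(/C)[C@H](O)[C@H]4COC(C)(C)O4 | intermediate
23 | C7 silyl ether acetonide (6R,7S,8Z,10S,11R,12S,14R) | CO[C@H]1C[C@H](C)Cc2cc(O[Si](C(C)C)(C(C)C)C(C)C)cc(-n3c(C)ccc3C)c2O[C@@H]1[C@@H](C)/C=C(/C)[C@H](O[Si](C)(C)C(C)(C)C)[C@H]4COC(C)(C)O4 | intermediate
24 | C5,C6 diol (6R,7S,8Z,10S,11R,12S,14R) | CO[C@H]1C[C@H](C)Cc2cc(O[Si](C(C)C)(C(C)C)C(C)C)cc(-n3c(C)ccc3C)c2O[C@@H]1[C@@H](C)/C=C(/C)[C@H](O[Si](C)(C)C(C)(C)C)[C@H](O)CO | intermediate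
25 | C5 acetate, C6 alcohol (6R,7S) | CO[C@H]1C[C@H](C)Cc2cc(O[Si](C(C)C)(C(C)C)C(C)C)cc(-n3c(C)ccc3C)c2O[C@@H]1[C@@H](C)/C=C(/C)[C@H](O[Si](C)(C)C(C)(C)C)[C@H](O)COC(C)=O | intermediate
26 | C5 acetate, C6 mesylate (6R,7S) | CO[C@H]1C[C@H](C)Cc2cc(O[Si](C(C)C)(C(C)C)C(C)C)cc(-n3c(C)ccc3C)c2O[C@@H]1[C@@H](C)/C=C(/C)[C@H](O[Si](C)(C)C(C)(C)C)[C@H](OS(C)(=O)=O)COC(C)=O | intermediate
27 | benzoxocane C5–C6 epoxide with pyrrole-masked aniline (6S,7S,8Z,10S,11R,12S,14R) | CO[C@H]1C[C@H](C)Cc2cc(O[Si](C(C)C)(C(C)C)C(C)C)cc(-n3c(C)ccc3C)c2O[C@@H]1[C@@H](C)/C=C(/C)[C@H](O[Si](C)(C)C(C)(C)C)[C@@H]4CO4 | intermediate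
28 | 2-methylprop-2-en-1-ol | C=C(C)CO | starting material
29 | (R)-(2-methyloxiran-2-yl)methanol | C[C@]1(CO1)CO | intermediate
30 | (S)-triethyl[(2-methyloxiran-2-yl)methoxy]silane | C[C@]1(CO1)CO[Si](CC)(CC)CC | intermediate
31 | 2-(tert-butyldimethylsilyl)-1,3-dithiane | CC(C)(C)[Si](C)(C)C1SCCCS1 | starting material
32 | 2-lithio-2-(tert-butyldimethylsilyl)-1,3-dithiane | [Li]C1(SCCCS1)[Si](C)(C)C(C)(C)C | intermediate
33 | lithium (S)-alkoxide from 32 and 30 (silicon still on C4) | C([C@](C)(O[Li])CO[Si](CC)(CC)CC)C1(SCCCS1)[Si](C)(C)C(C)(C)C | intermediate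
34 | 2-lithio-1,3-dithiane after Brook rearrangement (2S, 2-OTBS, 1-OTES) | C([C@](C)(O[Si](C)(C)C(C)(C)C)CO[Si](CC)(CC)CC)C1([Li])SCCCS1 | intermediate
35 | C1–C21 seco chain with C4 dithiane, 6-OH (2S,6S,7S,8Z,10S,11R,12S,14R) | CO[C@H]1C[C@H](C)Cc2cc(O[Si](C(C)C)(C(C)C)C(C)C)cc(-n3c(C)ccc3C)c2O[C@@H]1[C@@H](C)/C=C(/C)[C@H](O[Si](C)(C)C(C)(C)C)[C@@H](O)CC4(SCCCS4)C[C@](C)(O[Si](C)(C)C(C)(C)C)CO[Si](CC)(CC)CC | intermediate
36 | C6 methyl ether of 35 | CO[C@H]1C[C@H](C)Cc2cc(O[Si](C(C)C)(C(C)C)C(C)C)cc(-n3c(C)ccc3C)c2O[C@@H]1[C@@H](C)/C=C(/C)[C@H](O[Si](C)(C)C(C)(C)C)[C@@H](OC)CC4(SCCCS4)C[C@](C)(O[Si](C)(C)C(C)(C)C)CO[Si](CC)(CC)CC | intermediate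
37 | C1 primary alcohol | CO[C@H]1C[C@H](C)Cc2cc(O[Si](C(C)C)(C(C)C)C(C)C)cc(-n3c(C)ccc3C)c2O[C@@H]1[C@@H](C)/C=C(/C)[C@H](O[Si](C)(C)C(C)(C)C)[C@@H](OC)CC4(SCCCS4)C[C@](C)(O[Si](C)(C)C(C)(C)C)CO | intermediate
38 | C1 aldehyde | CO[C@H]1C[C@H](C)Cc2cc(O[Si](C(C)C)(C(C)C)C(C)C)cc(-n3c(C)ccc3C)c2O[C@@H]1[C@@H](C)/C=C(/C)[C@H](O[Si](C)(C)C(C)(C)C)[C@@H](OC)CC4(SCCCS4)C[C@](C)(O[Si](C)(C)C(C)(C)C)C=O | intermediate
39 | C1 carboxylic acid | CO[C@H]1C[C@H](C)Cc2cc(O[Si](C(C)C)(C(C)C)C(C)C)cc(-n3c(C)ccc3C)c2O[C@@H]1[C@@H](C)/C=C(/C)[C@H](O[Si](C)(C)C(C)(C)C)[C@@H](OC)CC4(SCCCS4)C[C@](C)(O[Si](C)(C)C(C)(C)C)C(=O)O | intermediate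
40 | seco amino acid (20-NH2) | CO[C@H]1C[C@H](C)Cc2cc(O[Si](C(C)C)(C(C)C)C(C)C)cc(N)c2O[C@@H]1[C@@H](C)/C=C(/C)[C@H](O[Si](C)(C)C(C)(C)C)[C@@H](OC)CC4(SCCCS4)C[C@](C)(O[Si](C)(C)C(C)(C)C)C(=O)O | intermediate
41 | macrolactam with C4 dithiane, 2-OTBS, 7-OTBS, 18-OTIPS | CO[C@H]1C[C@H](C)Cc2cc(O[Si](C(C)C)(C(C)C)C(C)C)cc3c2O[C@@H]1[C@@H](C)/C=C(/C)[C@H](O[Si](C)(C)C(C)(C)C)[C@@H](OC)CC4(SCCCS4)C[C@](C)(O[Si](C)(C)C(C)(C)C)C(=O)N3 | intermediate
42 | C7 alcohol macrolactam | CO[C@H]1C[C@H](C)Cc2cc(O[Si](C(C)C)(C(C)C)C(C)C)cc3c2O[C@@H]1[C@@H](C)/C=C(/C)[C@H](O)[C@@H](OC)CC4(SCCCS4)C[C@](C)(O[Si](C)(C)C(C)(C)C)C(=O)N3 | intermediate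
43 | C7 N-trichloroacetyl carbamate macrolactam | CO[C@H]1C[C@H](C)Cc2cc(O[Si](C(C)C)(C(C)C)C(C)C)cc3c2O[C@@H]1[C@@H](C)/C=C(/C)[C@H](OC(=O)NC(=O)C(Cl)(Cl)Cl)[C@@H](OC)CC4(SCCCS4)C[C@](C)(O[Si](C)(C)C(C)(C)C)C(=O)N3 | intermediate
44 | C7 carbamate macrolactam with C4 dithiane | CO[C@H]1C[C@H](C)Cc2cc(O[Si](C(C)C)(C(C)C)C(C)C)cc3c2O[C@@H]1[C@@H](C)/C=C(/C)[C@H](OC(N)=O)[C@@H](OC)CC4(SCCCS4)C[C@](C)(O[Si](C)(C)C(C)(C)C)C(=O)N3 | intermediate
45 | C4 ketone macrolactam, 2-OTBS, 18-OTIPS | CO[C@H]1C[C@H](C)Cc2cc(O[Si](C(C)C)(C(C)C)C(C)C)cc3c2O[C@@H]1[C@@H](C)/C=C(/C)[C@H](OC(N)=O)[C@@H](OC)CC(=O)C[C@](C)(O[Si](C)(C)C(C)(C)C)C(=O)N3 | intermediate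
46 | CNP0122739.1 (2S,6S,7S,8Z,10S,11R,12S,14R) | CO[C@H]1C[C@H](C)Cc2cc(O)cc3c2O[C@@H]1[C@@H](C)/C=C(/C)[C@H](OC(N)=O)[C@@H](OC)CC(=O)C[C@](C)(O)C(=O)N3 | target

## Step count and least certain steps

Total: 31 steps. Longest linear sequence: 27 steps (steps 3 to 18 from 5, then steps 21 to 31).

**Step 21 (key step).** The bulky silyl dithiane anion may open the 2,2-disubstituted epoxide sluggishly. After the HMPA-triggered silyl shift, the new carbanion may be quenched by proton transfer before it alkylates the hindered second epoxide, or the silyl group may scramble to the C6 alkoxide. Fallback: a stepwise double alkylation without the relay. It sets out from 30 and 27: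
- lithiated 1,3-dithiane (n-BuLi, THF) opens 30 to the dithianyl tertiary alcohol F2;
- TBSOTf and 2,6-lutidine give the silyl ether F3;
- deprotonation of F3 (t-BuLi, THF/HMPA, −78 °C) gives 34 directly, which is alkylated with 27.

It comes back to the route at 35.

**Step 5.** Incomplete equilibration of the allylborane to its E isomer, or competition between reagent and substrate control, would erode the anti and the facial selectivity. Fallback: a chromium-mediated gamma-methoxyallylation (CrCl2, Me3SiI, acrolein dimethyl acetal, THF, −30 °C). The E-configured allylchromium species adds through a chair transition state (anti) and the aldehyde alone supplies Felkin–Anh control. It runs from 7 to 9 and makes no new compound.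

**Step 9.** Binding of the catalyst to the nitro or aryl ether oxygen, or the flexibility of the eight-membered ring, could lower the facial selectivity, and alkene migration could compete. Fallback: replace substrate direction by catalyst control, using a chiral iridium phosphine–oxazoline complex, [Ir(cod)(t-Bu-PHOX)]B[3,5-(CF3)2C6H3]4, under H2 pressure, with the ligand enantiomer chosen to match. It runs from 12 to 13 and makes no new compound.

**Step 14.** Incomplete transmetalation or partial chelation would lower the Felkin–Anh preference at C7, and the basic alkenyl metal could enolise the aldehyde. Fallback: from the C7-epimeric mixture of 22, Dess–Martin oxidation gives the enone F1, and Zn(BH4)2 (Et2O, −20 °C) reduces it in the 1,2 sense under chelation with the alpha-oxygen, which gives the 6,7-anti alcohol. It comes back to the route at 22.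

**Step 25.** Hypochlorous acid may escape the scavenger and oxidise the thioketal sulfur or chlorinate the pyrrole. Fallback without chlorine, setting out from 38: pyridinium dichromate, (C5H5NH)2Cr2O7 (hexavalent chromium), with MeOH in DMF oxidises the methyl hemiacetal to the methyl ester F4, and Me3SnOH in 1,2-dichloroethane at 80 °C cleaves the hindered ester. It comes back to the route at 39.

**Step 27.** Acylation of the hindered, weakly nucleophilic aniline by the alpha-quaternary activated acid may be slower than oligomerisation or decay of the activated species. Fallback: reverse the activation. It sets out from 40: Me3SiCHN2 in MeOH/toluene gives the amino methyl ester F5, and AlMe3 in toluene at 80 °C under high dilution turns the aniline into an aluminium amide that attacks the ester. It comes back to the route at 41.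

## Further compounds

F0 | step 5 | none | none
F0 | step 9 | none | none
F1 | step 14 | C7 enone acetonide (6R,8Z,10S,11R,12S,14R) | CO[C@H]1C[C@H](C)Cc2cc(O[Si](C(C)C)(C(C)C)C(C)C)cc(-n3c(C)ccc3C)c2O[C@@H]1[C@@H](C)/C=C(/C)C(=O)[C@H]4COC(C)(C)O4
F2 | step 21 | (S)-1-(1,3-dithian-2-yl)-2-methyl-3-(triethylsilyloxy)propan-2-ol | C[C@](O)(CC1SCCCS1)CO[Si](CC)(CC)CC
F3 | step 21 | 2-[(S)-2-(tert-butyldimethylsilyloxy)-2-methyl-3-(triethylsilyloxy)propyl]-1,3-dithiane | C[C@](O[Si](C)(C)C(C)(C)C)(CC1SCCCS1)CO[Si](CC)(CC)CC
F4 | step 25 | C1 methyl ester of 39 (pyrrole retained) | CO[C@H]1C[C@H](C)Cc2cc(O[Si](C(C)C)(C(C)C)C(C)C)cc(-n3c(C)ccc3C)c2O[C@@H]1[C@@H](C)/C=C(/C)[C@H](O[Si](C)(C)C(C)(C)C)[C@@H](OC)CC4(SCCCS4)C[C@](C)(O[Si](C)(C)C(C)(C)C)C(=O)OC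
F5 | step 27 | methyl ester of seco amino acid 40 | CO[C@H]1C[C@H](C)Cc2cc(O[Si](C(C)C)(C(C)C)C(C)C)cc(N)c2O[C@@H]1[C@@H](C)/C=C(/C)[C@H](O[Si](C)(C)C(C)(C)C)[C@@H](OC)CC4(SCCCS4)C[C@](C)(O[Si](C)(C)C(C)(C)C)C(=O)OC
A1 | alternative 1 | nitro benzoxocine with C13=C14 alkene (identical with 12) | CO[C@H]1/C=C(/C)Cc2cc(O[Si](C(C)C)(C(C)C)C(C)C)cc([N+](=O)[O-])c2O[C@@H]1[C@@H](C)CO[Si](C)(C)C(C)(C)C
A2 | alternative 2 | open-chain C1 primary amide with C20 aryl bromide and C4 dioxolane | CO[C@H]1C[C@H](C)Cc2cc(OCOC)cc(Br)c2O[C@@H]1[C@@H](C)/C=C(/C)[C@H](O[Si](C)(C)C(C)(C)C)[C@@H](OC)CC4(OCCO4)C[C@](C)(O)C(N)=O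
A3 | alternative 2 | protected macrolactam with C4 dioxolane | CO[C@H]1C[C@H](C)Cc2cc(OCOC)cc3c2O[C@@H]1[C@@H](C)/C=C(/C)[C@H](O[Si](C)(C)C(C)(C)C)[C@@H](OC)CC4(OCCO4)C[C@](C)(O)C(=O)N3
A4 | alternative 3 | C20 isocyanide with C2 methyl ketone and C4 dithiane | CO[C@H]1C[C@H](C)Cc2cc(O[Si](C(C)C)(C(C)C)C(C)C)cc([N+]#[C-])c2O[C@@H]1[C@@H](C)/C=C(/C)[C@H](OC(N)=O)[C@@H](OC)CC4(SCCCS4)CC(C)=O
A5 | alternative 3 | macrolactam with C2 tertiary alcohol and C4 dithiane | CO[C@H]1C[C@H](C)Cc2cc(O[Si](C(C)C)(C(C)C)C(C)C)cc3c2O[C@@H]1[C@@H](C)/C=C(/C)[C@H](OC(N)=O)[C@@H](OC)CC4(SCCCS4)C[C@](C)(O)C(=O)N3
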